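## Structural features

Carotenoid numbering is used throughout. The ring is C2–C3–C4–C5–C6, C1(=C16)(C17) is the isopropenyl group on C2, C18 is the methyl group on C5, and the chain runs from C7 (on C6) over C15/C15′ to the open end C1′. The target (C40H56O) is one cyclopentane joined through the single bond C6–C7 to an all-E decaene (C7=C8 to C5′=C6′, methyl branches at C9, C13, C13′, C9′, C5′) that ends in an isolated C1′=C2′ prenyl unit. The only stereocentres, C5 (tertiary carbinol), C6 and C2, are contiguous and all R. Reading the SMILES places C18, C7 and C1 on one face of the ring and the hydroxyl group alone on the other. C6 therefore carries the chain cis to both neighbouring carbon substituents, which is the most crowded and least stable arrangement. Any intermediate that makes H6 acidic (a C7 aldehyde, ester or nitrile) invites epimerisation, and a C7 carbonyl next to the C5 hydroxyl also invites retro-aldol cleavage or dehydration. The fragile groups are the tertiary alcohol (its loss with H6 would extend the chromophore), the decaene (acid, light, oxygen, electrophiles) and the two isolated electron-rich alkenes, which compete for any electrophilic reagent. The polyene is routine carotenoid work, so the real difficulty is the all-cis-carbon stereotriad together with the ring–chain junction. The key step exploits two facts: the end group C1–C7/C16–C18 is a geranyl skeleton with one extra bond, C2–C6, and the cis pair C6–C7 and C2–C1(=C16), with a hydrogen on C7 that can be traced back to C16, is the retron of an intramolecular Alder-ene reaction.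

## Logic of the disconnections

**13 to 12.** Only the O–Si bond at C5 is cut. The oxygen has to be masked while C7 is a carbanion, because a free C5 alkoxide could attack the heteroaryl sulfone. The gain is safety rather than simplicity. The forward step must be a fluoride cleavage mild enough for a decaene and for a tertiary alcohol that eliminates easily.

**12 to 7 + 11.** C7=C8 is cut with the ring half as the nucleophile. This is the one polyene bond whose cleavage keeps C6 free of any acidifying group, since in 7 H6 is β and not α to sulfur. It divides C40 into C10 + C30 and isolates all three stereocentres in a small fragment. The forward step must be E-selective, must tolerate a β-branched carbanion and must leave C6 untouched.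

**11 to 9 + 10.** C7′=C8′ is cut. The electrophile that results, 10, is C2-symmetric, so either terminus gives the same product, and the open end group arrives as an intact C10 unit. The forward step must stop after one olefination and must keep C5′=C6′ as E.

**9 to 8.** The C–P bond is cut, which leads back to a purchasable allylic bromide. The only demand is substitution without allylic transposition.

**7 to 6 (key).** The bonds C2–C6 and C7–H are cut and the C1=C16 π bond is returned to C1=C2, so the ring opens to an acyclic isomer. One ring and two stereocentres (C2, C6) disappear, no atom is added or lost, and what remains has a single stereocentre (C5). In one sentence: a thermal intramolecular Alder-ene reaction of acyclic 6 closes the cyclopentane of 7. That sentence does not fit the route drawn first (Alternative 1). The forward step must be cis-selective at C2/C6, must read C5 so that oxygen ends up trans to C7, and must form C2–C6 rather than C2–C7.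

**6 to 5.** The O–Si bond is cut. The silyl group is installed before the key step because it is meant to act there as the large, polar substituent on C5. A silyl triflate is needed for a hindered tertiary alcohol.

**5 to 4.** The C6=C7 π bond is exchanged for a C6–O bond, which regenerates an epoxide. The C5–O bond is never broken, so C5 can be taken from an epoxide of known configuration, while the C6 centre of 4 is sacrificed on purpose. The forward step must give the E vinyl sulfone only.

**4 to 3 to 2.** The two S=O bonds and then the C7–S bond are cut, which leads to an epoxy alcohol. Sulfur is introduced at a primary carbon with no effect on the stereocentres. The oxidation must be chemoselective for sulfur in the presence of a trisubstituted alkene and an epoxide.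

**2 to 1.** The two C–O bonds of the epoxide are cut. All ten carbons of the end group then come from one achiral, cheap allylic alcohol, and the absolute configuration comes from a catalyst. The epoxidation must touch only the allylic alkene.

## Other disconnections considered

**Alternative 1:** (first to come to mind) Here the polyene is cut at C11=C12 and C11′=C12′ (C15 + C10 + C15 double Wittig) and the ring at C5–C6. The ring double bond of (R)-limonene A1 is cleaved oxidatively to keto aldehyde A2, and an intramolecular aldol reaction of the C6 enol(ate) onto the C5 ketone gives hydroxy aldehyde A3, which is then extended from C7. C2 comes from the chiral pool, but C5 and C6 are set in a reversible step. H6 is α to the aldehyde in A3, so C6 relaxes to the arrangement trans to the isopropenyl group. The β-hydroxy aldehyde also dehydrates readily to the conjugated enal, which erases C5 and C6 together. The target needs the least stable of the four aldol diastereomers, and nothing in A2 favours it. Every later basic olefination at C7 repeats the epimerisation risk. The chosen plan never places an acidifying group on C7 while H6 is α to it.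

**Alternative 2:** (biomimetic) This plan cuts C2–C6 at the C40 stage. A Lewis acid opens (5R,6R)-5,6-epoxide A4 at C6 (polyene-stabilised cation), C1=C2 captures it, and C16 loses a proton. Anti opening of the E epoxide would set C5/C6 correctly, but nothing ties C1 to the face of C7. In an open cationic closure the bulky C1 cation should prefer the side of H6. There it lies cis to the C5 oxygen and can be captured internally instead of losing a proton. A delocalised decaenyl cation also threatens E/Z scrambling and attack of the oxygen at C8. Making A4 needs the same asymmetric epoxidation plus a longer polyene assembly that carries an acid-labile vinyl epoxide. The ene reaction keeps the same bond construction but replaces the open cation with a cyclic array that enforces the cis relationship.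

**Alternative 3:** The single bond C6–C7 is cut here. Trisubstituted epoxide A5 (oxygen trans to the isopropenyl group) is opened at C6 in an SN2 reaction by a metalated C6 enyne, giving enynol A6, and the alkyne is then reduced to the E alkene. Epoxidation anti to the isopropenyl group and inversion at C6 would give the correct triad by stereospecific steps. However, the nucleophile has to approach C6 on the face of the adjacent isopropenyl group while C5 is tertiary, so elimination to an allylic alcohol or opening at C5 under Lewis-acidic activation are serious competitors. The step sets only one stereocentre and closes no ring. A5 itself needs a multistep ring synthesis, and the alkyne costs extra steps. The chosen plan makes the ring and two centres at once from an acyclic isomer.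

Key step: step 6

Assumption: the all-E C20 dialdehyde 10 and bromide 8 are treated as purchasable building blocks, and all operations on polyenes are run under argon in dim light.

Step 1
Reactants: 1 geraniol
Product: 2 (2R,3R)-2,3-epoxygeraniol
Conditions: Ti(OiPr)4 (5 mol %), D-(−)-diethyl tartrate (6 mol %), t-BuOOH (decane), 4 Å MS, CH2Cl2, −20 °C
Reagents that add atoms: tert-butyl hydroperoxide, CC(C)(C)OO
Why: Sharpless asymmetric epoxidation; the titanium tartrate complex binds the allylic alcohol, so only the future C5=C6 alkene reacts and the isolated prenyl alkene is left alone. With the D-(−)-tartrate the E allylic alcohol should give the (2R,3R)-epoxide, which fixes the future C5 as R.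

Step 2
Reactants: 2 (2R,3R)-2,3-epoxygeraniol
Product: 3 epoxy sulfide, 2-({[(2S,3R)-3-methyl-3-(4-methylpent-3-en-1-yl)oxiran-2-yl]methyl}sulfanyl)-1,3-benzothiazole
Conditions: 2-mercaptobenzothiazole, PPh3, DIAD, THF, 0 °C to rt
Reagents that add atoms: 2-mercaptobenzothiazole, Sc1nc2ccccc2s1
Why: Mitsunobu thioetherification at the primary carbon C7 under neutral conditions, so no epoxide migration is expected. Neither stereocentre is touched; the descriptor at the oxirane CH changes from R to S only because sulfur raises the priority of C7.

Step 3
Reactants: 3 epoxy sulfide
Product: 4 epoxy sulfone, 2-({[(2S,3R)-3-methyl-3-(4-methylpent-3-en-1-yl)oxiran-2-yl]methyl}sulfonyl)-1,3-benzothiazole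
Conditions: (NH4)6Mo7O24·4H2O (10 mol %), 30% aq H2O2, EtOH, 0 °C to rt
Reagents that add atoms: hydrogen peroxide, OO
Why: Peroxomolybdate oxidation of a heteroaryl sulfide to the sulfone, the standard entry to Julia–Kocienski reagents. It transfers oxygen to sulfur much faster than to an unactivated trisubstituted alkene. No base is added, so the product does not isomerise in the presence of hydroperoxide.

Step 4
Reactants: 4 epoxy sulfone
Product: 5 (1E,3R)-1-(1,3-benzothiazol-2-ylsulfonyl)-3,7-dimethylocta-1,6-dien-3-ol
Conditions: DBU (20 mol %), CH2Cl2, 0 °C to rt
Reagents that add atoms: none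
Why: Base-induced isomerisation of a β,γ-epoxy sulfone (E1cB type): deprotonation at C7 expels the C6–O bond, and the alkoxide is reprotonated, so the base is catalytic. The C5–O bond is not involved, so C5 stays R, and the less strained E vinyl sulfone should form.

Step 5
Reactants: 5 γ-hydroxy vinyl sulfone
Product: 6 2-{[(1E,3R)-3,7-dimethyl-3-(triethylsilyloxy)octa-1,6-dien-1-yl]sulfonyl}-1,3-benzothiazole
Conditions: Et3SiOTf, 2,6-lutidine, CH2Cl2, −78 to 0 °C
Reagents that add atoms: triethylsilyl trifluoromethanesulfonate, CC[Si](CC)(CC)OS(=O)(=O)C(F)(F)F
Why: Silylation of a hindered tertiary alcohol with a silyl triflate; the electron-poor alkene suppresses ionisation at C5. The ether serves as the large polar group in step 6 and keeps the oxygen away from the heteroaryl sulfone in step 9.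

Step 6
Reactants: 6 acyclic silyloxy vinyl sulfone
Product: 7 2-({[(1R,2R,5R)-2-methyl-5-(prop-1-en-2-yl)-2-(triethylsilyloxy)cyclopentyl]methyl}sulfonyl)-1,3-benzothiazole
Conditions: toluene (0.02 M), BHT (5 mol %), base-washed sealed tube, argon, 150–170 °C
Reagents that add atoms: none
Why: This is a concerted but asynchronous six-electron Alder-ene reaction in which the nucleophilic C2 terminus of the C1=C2 prenyl π bond attacks C6 (the β-carbon of the vinyl sulfone), an allylic hydrogen of a C1 methyl group migrates suprafacially to C7 and the π bond moves to C1=C16, so that the isopropenyl group, the C7 methylene and the ring arise in one reagent-free isomerisation. The closest known reaction type is the thermal type 1 intramolecular ene cyclisation of 1,6-dienes that carry an acceptor on the enophile, which closes cyclopentanes and pyrrolidines with cis-vicinal CH2-acceptor and isopropenyl groups. The single ring is closed by forming C2–C6 across the three-atom tether C3–C4–C5 (5-exo with respect to both π bonds), while the alternative C2–C7 union to a six-membered ring is polarity-mismatched because C7 is α to sulfur. C2 and C6 are set together, because the hydrogen bridge C16···H···C7 ties C1 and C7 into a six-membered array fused to the forming ring, and only the cis-fused array keeps C3 and C5 within reach of the one-atom link C4, whereas the trans-fused one needs roughly 60° more twist about the forming bond. The sense relative to C5 is controlled by the quaternary carbinol carbon, since the tether atom C4 must sit on the C6–H side, which leaves one site antiperiplanar to the forming bond and one inside site next to C7. The large, electron-withdrawing OSiEt3 group should take the antiperiplanar site (Felkin–Anh-type arrangement, σ*C–O aligned with the acceptor π*, most free space) and the methyl group C18 the inside site, which is tolerable because the E sulfone leaves only hydrogen on C7 cis to C5; this puts oxygen trans and C18 cis to C7 and turns 5R into 2R,6R. The step needs face selectivity at C6=C7 and survival of the sulfone, and the substrate helps through the gem-disubstitution at C5, the absence of any γ-hydrogen (no drift to an allyl sulfone) and, together with high dilution, a radical inhibitor.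

Step 7
Reactants: 8 geranyl bromide
Product: 9 diethyl [(2E)-3,7-dimethylocta-2,6-dien-1-yl]phosphonate
Conditions: P(OEt)3 (neat), 130 °C
Reagents that add atoms: triethyl phosphite, CCOP(OCC)OCC
Why: Michaelis–Arbuzov reaction; attack of phosphorus at the primary allylic carbon followed by dealkylation by bromide. The E trisubstituted alkene is not involved.

Step 8
Reactants: 9 diethyl geranylphosphonate; 10 crocetindial (8,8′-diapocarotene-8,8′-dial, all-E)
Product: 11 apo-8′-lycopenal, all-E 2,6,11,15,19,23-hexamethyltetracosa-2,4,6,8,10,12,14,16,18,22-decaenal
Conditions: KOt-Bu added to 9 + 10 (3 equiv), THF–DMSO, −20 to 0 °C; unreacted 10 recovered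
Reagents that add atoms: none
Why: Horner–Wadsworth–Emmons olefination with an allylic phosphonate, a standard E-selective way to extend carotenoid polyenes. The symmetry of 10 makes both termini equivalent, and its excess favours the mono-adduct. Low temperature limits E/Z equilibration of the allyl anion at C5′=C6′.

Step 9
Reactants: 7 ring sulfone; 11 apo-8′-lycopenal
Product: 12 triethylsilyl ether of the target, (2R,5R,6R)
Conditions: NaHMDS added last to 7 + 11, THF, −78 °C to rt
Reagents that add atoms: none
Why: Julia–Kocienski olefination: the C7 carbanion adds to the C8 aldehyde, and Smiles transfer of the benzothiazolyl group to oxygen followed by loss of SO2 and the aryloxide gives C7=C8. Alkyl benzothiazolyl sulfones combined with conjugated aldehydes are the E-favouring pairing. H6 is β to sulfur and there is no β leaving group, so C6, C5 and C2 are not at risk.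

Step 10
Reactants: 12 silyl ether of the target
Product: 13 target, (1R,2R,3R)-1-methyl-2-[(all-E)-polyenyl]-3-(prop-1-en-2-yl)cyclopentan-1-ol (2R,5R,6R in carotenoid numbering)
Conditions: Bu4NF, AcOH (1:1), THF, 0 °C to rt
Reagents that add atoms: none
Why: Fluoride cleavage of the Si–O bond. The C5–O bond is not broken, so the configuration is retained, and the acetate buffer avoids both acid (dehydration into the chromophore) and strongly basic alkoxide.

## Compound list

1 | geraniol, (2E)-3,7-dimethylocta-2,6-dien-1-ol | CC(C)=CCC/C(C)=C/CO | starting material
2 | (2R,3R)-2,3-epoxygeraniol, [(2R,3R)-3-methyl-3-(4-methylpent-3-en-1-yl)oxiran-2-yl]methanol | OC[C@H]1O[C@]1(C)CCC=C(C)C | intermediate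
3 | 2-({[(2S,3R)-3-methyl-3-(4-methylpent-3-en-1-yl)oxiran-2-yl]methyl}sulfanyl)-1,3-benzothiazole | S(C[C@H]1O[C@]1(C)CCC=C(C)C)c1nc2ccccc2s1 | intermediate
4 | 2-({[(2S,3R)-3-methyl-3-(4-methylpent-3-en-1-yl)oxiran-2-yl]methyl}sulfonyl)-1,3-benzothiazole | O=S(=O)(C[C@H]1O[C@]1(C)CCC=C(C)C)c1nc2ccccc2s1 | intermediate
5 | (1E,3R)-1-(1,3-benzothiazol-2-ylsulfonyl)-3,7-dimethylocta-1,6-dien-3-ol | O=S(=O)(/C=C/[C@](C)(O)CCC=C(C)C)c1nc2ccccc2s1 | intermediate
6 | 2-{[(1E,3R)-3,7-dimethyl-3-(triethylsilyloxy)octa-1,6-dien-1-yl]sulfonyl}-1,3-benzothiazole | O=S(=O)(/C=C/[C@](C)(O[Si](CC)(CC)CC)CCC=C(C)C)c1nc2ccccc2s1 | intermediate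
7 | 2-({[(1R,2R,5R)-2-methyl-5-(prop-1-en-2-yl)-2-(triethylsilyloxy)cyclopentyl]methyl}sulfonyl)-1,3-benzothiazole | C=C(C)[C@@H]1CC[C@@](C)(O[Si](CC)(CC)CC)[C@@H]1CS(=O)(=O)c1nc2ccccc2s1 | intermediate
8 | geranyl bromide, (2E)-1-bromo-3,7-dimethylocta-2,6-diene | CC(C)=CCC/C(C)=C/CBr | starting material
9 | diethyl [(2E)-3,7-dimethylocta-2,6-dien-1-yl]phosphonate | CCOP(=O)(C/C=C(\C)CCC=C(C)C)OCC | intermediate
10 | crocetindial, all-E 2,6,11,15-tetramethylhexadeca-2,4,6,8,10,12,14-heptaenedial | O=C/C(C)=C/C=C/C(C)=C/C=C/C=C(C)/C=C/C=C(C)/C=O | starting material
11 | apo-8′-lycopenal, all-E 2,6,11,15,19,23-hexamethyltetracosa-2,4,6,8,10,12,14,16,18,22-decaenal | O=C/C(C)=C/C=C/C(C)=C/C=C/C=C(C)/C=C/C=C(C)/C=C/C=C(\C)CCC=C(C)C | intermediate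
12 | (2R,5R,6R)-5-O-triethylsilyl ether of the target | C=C(C)[C@@H]1CC[C@@](C)(O[Si](CC)(CC)CC)[C@@H]1/C=C/C(C)=C/C=C/C(C)=C/C=C/C=C(C)/C=C/C=C(C)/C=C/C=C(\C)CCC=C(C)C | intermediate
13 | CNP0222499.3 | C=C(C)[C@@H]1CC[C@@](C)(O)[C@@H]1/C=C/C(C)=C/C=C/C(C)=C/C=C/C=C(C)/C=C/C=C(C)/C=C/C=C(\C)CCC=C(C)C | target

Total step count: 10. Longest linear sequence: 8 steps (1–6, 9, 10).

## Least certain steps

**Step 6 (key step).** The most likely failure is leakage between the two faces of C6=C7. Close to the reacting carbon, methyl and silyloxy differ little in size, so exchange of the antiperiplanar and inside sites would weaken the relay from C5 to C6 and C2. In addition C6 is neopentylic, so closure may need a temperature at which the heteroaryl sulfone starts to degrade.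

The fallback replaces the migrating hydrogen with a metal, so that the same cyclic array is reached at or below room temperature, where any facial bias counts for more. It sets out from 6. Ene-type chlorination of the prenyl alkene (Ca(OCl)2, CO2, CH2Cl2–water; the vinyl sulfone is inert to electrophilic chlorine) gives the transposed secondary allylic chloride F1. This is metalated in situ under zerovalent palladium catalysis (Pd(PPh3)4, Et2Zn, THF) and closes through C2 onto C6 by an intramolecular zinc-ene reaction. Protonation of the α-sulfonyl organozinc on work-up returns the route to 7.

**Step 9.** The β-branched carbanion may add slowly to a poorly electrophilic, α-methyl-branched polyenal. That gives time for self-condensation of the sulfone by ipso attack, for vinylogous deprotonation of the aldehyde, or for silyl migration from oxygen to C7, and the E selectivity may be incomplete. The fallback reverses the order of the two unions. It sets out from 7 and 10. The Julia–Kocienski reaction is run on a large excess of the cheap symmetric dialdehyde to give the ring-bearing C30 aldehyde F2. The reliable Horner–Wadsworth–Emmons reaction with 9 is then used last and returns the route to 12.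

**Step 8.** The most likely failures are over-reaction to the double adduct and sluggish, heterogeneous reaction caused by the low solubility of the dialdehyde. A minor risk is loss of E geometry at C5′=C6′ through equilibration of the allyl anion. The fallback desymmetrises by protection. It sets out from 10, which with one equivalent of 2,2-dimethylpropane-1,3-diol and pyridinium tosylate gives the more soluble mono-acetal F3. Olefination with an excess of 9 gives the C30 acetal F4, and mild aqueous oxalic acid returns the route to 11.

**Step 3.** The second oxygen transfer to an electron-poor sulfoxide is slow. During that time the mildly acidic medium can solvolyse the trisubstituted epoxide, or the prenyl alkene can begin to be epoxidised. The fallback moves the epoxide opening ahead of the full oxidation. It sets out from 3. One equivalent of NaIO4 (aqueous MeOH, 0 °C) gives the epoxy sulfoxide F5, LiHMDS (THF, −78 °C) opens it to the γ-hydroxy vinyl sulfoxide F6, and the molybdate/H2O2 oxidation, now with no epoxide present, returns the route to 5.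

## Further compounds

F1 | step 6 | 2-{[(1E,3R)-6-chloro-3,7-dimethyl-3-(triethylsilyloxy)octa-1,7-dien-1-yl]sulfonyl}-1,3-benzothiazole (both epimers at the C–Cl carbon) | O=S(=O)(/C=C/[C@](C)(O[Si](CC)(CC)CC)CCC(Cl)C(C)=C)c1nc2ccccc2s1
F2 | step 9 | ring-bearing C30 aldehyde | C=C(C)[C@@H]1CC[C@@](C)(O[Si](CC)(CC)CC)[C@@H]1/C=C/C(C)=C/C=C/C(C)=C/C=C/C=C(C)/C=C/C=C(C)/C=O
F3 | step 8 | crocetindial mono(2,2-dimethylpropane-1,3-diyl) acetal | O=C/C(C)=C/C=C/C(C)=C/C=C/C=C(C)/C=C/C=C(C)/C1OCC(C)(C)CO1
F4 | step 8 | apo-8′-lycopenal 2,2-dimethylpropane-1,3-diyl acetal | CC(C)=CCC/C(C)=C/C=C/C(C)=C/C=C/C(C)=C/C=C/C=C(C)/C=C/C=C(C)/C1OCC(C)(C)CO1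
F5 | step 3 | 2-({[(2S,3R)-3-methyl-3-(4-methylpent-3-en-1-yl)oxiran-2-yl]methyl}sulfinyl)-1,3-benzothiazole (both epimers at sulfur) | O=S(C[C@H]1O[C@]1(C)CCC=C(C)C)c1nc2ccccc2s1
F6 | step 3 | (1E,3R)-1-(1,3-benzothiazol-2-ylsulfinyl)-3,7-dimethylocta-1,6-dien-3-ol | O=S(/C=C/[C@](C)(O)CCC=C(C)C)c1nc2ccccc2s1
A1 | alternative 1 | (R)-limonene | CC1=CC[C@@H](CC1)C(C)=C
A2 | alternative 1 | (3R)-6-oxo-3-(prop-1-en-2-yl)heptanal | C=C(C)[C@@H](CC=O)CCC(C)=O
A3 | alternative 1 | (1R,2R,5R)-2-hydroxy-2-methyl-5-(prop-1-en-2-yl)cyclopentane-1-carbaldehyde | C=C(C)[C@@H]1CC[C@@](C)(O)[C@@H]1C=O
A4 | alternative 2 | (5R,6R)-5,6-epoxy-5,6-dihydrolycopene | CC(C)=CCC/C(C)=C/C=C/C(C)=C/C=C/C(C)=C/C=C/C=C(C)/C=C/C=C(C)/C=C/[C@H]1O[C@]1(C)CCC=C(C)C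
A5 | alternative 3 | (1R,4S,5S)-1-methyl-4-(prop-1-en-2-yl)-6-oxabicyclo[3.1.0]hexane | C=C(C)[C@@H]1CC[C@@]2(C)O[C@@H]12
A6 | alternative 3 | (2E)-5-[(1S,2R,5R)-2-hydroxy-2-methyl-5-(prop-1-en-2-yl)cyclopentyl]-3-methylpent-2-en-4-yn-1-ol | C=C(C)[C@@H]1CC[C@@](C)(O)[C@@H]1C#C/C(C)=C/CO
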